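**Retrosynthetic overview** (bicyclo[3.2.1]octane locants: C1 bridgehead between the two carbonyls, C2 enone carbonyl, C3=C4 with the styryl group on C4, C5 bridgehead, C6 exo 3,5-dioxygenated aryl, C7 endo 3,4-dioxygenated aryl, C8 bridging carbonyl)
1. Enabling feature: in the six-membered ring C1–C2–C3–C4–C5–C8 the C2 carbonyl is β to the C8 carbonyl through bridgehead C1, and C1 is also the α-carbon next to aryl-bearing C7, so C1–C2 is a Claisen bond and C7–aryl a conjugate-addition bond that can be made in one operation.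
2. Cutting both gives a cyclopent-2-enone (C8=O, C1=C7) with the exo aryl on C6 and, trans to it on C5, a (2Z,4E)-dienyl Weinreb amide arm (C4, C3, C2), plus the catechol-type aryl Grignard reagent; the six-membered ring is closed last.
3. The five-membered ring (C1, C7, C6, C5, C8) is present from the start as (R)-4-silyloxycyclopent-2-enone: conjugate arylation sets C6, the regiodefined enolate is alkenylated at C5, and loss of silanol moves the enone to C1=C7.
4. The arm comes from protected 3,4-dihydroxybenzaldehyde by Takai olefination, Sonogashira coupling with a propiolic Weinreb amide and anti-hydroiodination.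
5. All phenols travel as tert-butyldimethylsilyl ethers and are freed at the end with HF·pyridine.

Key step: step 10

Assumption: commercial (R)-4-(tert-butyldimethylsilyloxy)cyclopent-2-en-1-one is the only source of absolute configuration (its stereocentre sets C6 and is destroyed in step 9), and N-methoxy-N-methylprop-2-ynamide is taken as a catalogue compound.

Abbreviations: TBS = tert-butyldimethylsilyl, TBSO = tert-butyldimethylsilyloxy, TMS = trimethylsilyl.

**Step 1**
Reactants: 1 5-bromobenzene-1,3-diol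
Product: 2 1-bromo-3,5-bis(TBSO)benzene
Conditions: TBSCl, imidazole, DMF, rt
Reagents that add atoms: tert-butyldimethylsilyl chloride, CC(C)(C)[Si](C)(C)Cl
Why: Imidazole-promoted silylation of phenols gives the bis-silyl ether, which tolerates Grignard formation because neither silyloxy group is ortho to bromine; no stereocentre is involved.

**Step 2**
Reactants: 3 4-bromobenzene-1,2-diol
Product: 4 4-bromo-1,2-bis(TBSO)benzene
Conditions: TBSCl, imidazole, DMF, rt
Reagents that add atoms: tert-butyldimethylsilyl chloride, CC(C)(C)[Si](C)(C)Cl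
Why: The same phenol silylation protects the catechol as a bis-silyl ether without creating a stereocentre.

**Step 3**
Reactants: 5 3,4-dihydroxybenzaldehyde
Product: 6 3,4-bis(TBSO)benzaldehyde
Conditions: TBSCl, imidazole, DMF, rt
Reagents that add atoms: tert-butyldimethylsilyl chloride, CC(C)(C)[Si](C)(C)Cl
Why: Phenol silylation leaves the aldehyde untouched and creates no stereocentre.

**Step 4**
Reactants: 6 3,4-bis(TBSO)benzaldehyde
Product: 7 (E)-4-(2-iodoethenyl)-1,2-bis(TBSO)benzene
Conditions: CrCl2, CHI3, THF, 0 °C to rt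
Reagents that add atoms: iodoform, IC(I)I
Why: Takai olefination with the gem-dichromium reagent from CHI3 and CrCl2 converts an aryl aldehyde into the vinyl iodide with the kinetically preferred E geometry under neutral conditions that spare aryl silyl ethers.

**Step 5**
Reactants: 7 (E)-4-(2-iodoethenyl)-1,2-bis(TBSO)benzene; 8 N-methoxy-N-methylprop-2-ynamide
Product: 9 (E)-5-[3,4-bis(TBSO)phenyl]-N-methoxy-N-methylpent-4-en-2-ynamide
Conditions: PdCl2(PPh3)2 (cat.), CuI (cat.), i-Pr2NH, THF, rt
Reagents that add atoms: none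
Why: Sonogashira coupling of a vinyl iodide with a terminal alkyne proceeds with retention of the E geometry, and the hindered amine base does not add to the ynamide or cleave aryl silyl ethers.

**Step 6**
Reactants: 9 (E)-5-[3,4-bis(TBSO)phenyl]-N-methoxy-N-methylpent-4-en-2-ynamide
Product: 10 (2Z,4E)-5-[3,4-bis(TBSO)phenyl]-3-iodo-N-methoxy-N-methylpenta-2,4-dienamide (iodine cis to the amide carbonyl)
Conditions: NaI, AcOH, 70 °C
Reagents that add atoms: sodium iodide, [Na+].[I-]
Why: Conjugate hydroiodination of an alkynyl carbonyl compound is a net anti addition (iodide to the β-carbon, proton to the α-carbon from the opposite side), which should place iodine cis to the amide carbonyl and fix the 2Z geometry needed later for ring closure.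

**Step 7**
Reactants: 11 (R)-4-(TBSO)cyclopent-2-en-1-one; 2 1-bromo-3,5-bis(TBSO)benzene
Product: 13 (3S,4R)-3-[3,5-bis(TBSO)phenyl]-4-(TBSO)-1-(trimethylsilyloxy)cyclopent-1-ene (aryl and silyloxy trans), via arylmagnesium bromide 12 (not isolated)
Conditions: 2, Mg, THF, 50 °C; then 11, CuBr·SMe2 (10 mol%), TMSCl, THF, −78 °C; Et3N, aq. NaHCO3
Reagents that add atoms: chlorotrimethylsilane, C[Si](C)(C)Cl
Why: Copper-catalysed conjugate addition of an aryl Grignard reagent with silyl chloride trapping should deliver the aryl group anti to the 4-silyloxy group (this sets C6) and capture the enolate regiospecifically on the carbon next to the new stereocentre, from which the β-silyloxy group cannot eliminate.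

**Step 8**
Reactants: 13 (3S,4R)-3-[3,5-bis(TBSO)phenyl]-4-(TBSO)-1-(trimethylsilyloxy)cyclopent-1-ene; 10 (2Z,4E)-5-[3,4-bis(TBSO)phenyl]-3-iodo-N-methoxy-N-methylpenta-2,4-dienamide
Product: 16 (2Z,4E)-5-[3,4-bis(TBSO)phenyl]-3-{(1S,2S,3R)-2-[3,5-bis(TBSO)phenyl]-3-(TBSO)-5-oxocyclopentyl}-N-methoxy-N-methylpenta-2,4-dienamide (arm trans to aryl; ring carbon cis to the amide carbonyl), via lithium enolate 14 (not isolated), via chlorozinc enolate 15 (not isolated)
Conditions: MeLi, THF, 0 °C; ZnCl2, −78 to 0 °C; 10, Pd(P(t-Bu)3)2 (5 mol%), THF, 0 °C to rt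
Reagents that add atoms: none
Why: Palladium-catalysed α-alkenylation of a regiodefined ketone enolate (Negishi type, zinc enolate released from the silyl enol ether) with a vinyl iodide proceeds with retention of alkene geometry, and the arm should enter anti to the adjacent aryl group, which is also the thermodynamically preferred arrangement at this epimerisable α-carbon (sets C5).

**Step 9**
Reactants: 16 β-silyloxy ketone from step 8
Product: 17 (2Z,4E)-5-[3,4-bis(TBSO)phenyl]-3-{(1S,2S)-2-[3,5-bis(TBSO)phenyl]-5-oxocyclopent-3-en-1-yl}-N-methoxy-N-methylpenta-2,4-dienamide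
Conditions: DBU, CH2Cl2, −20 to 0 °C
Reagents that add atoms: none
Why: E1cB elimination of the β-silyloxy group through the enolate on the methylene side unveils the cyclopent-2-enone; the silyloxy stereocentre is deleted after it has relayed the absolute configuration, and the arm stays trans to the aryl group.

**Step 10**
Reactants: 17 enone Weinreb amide from step 9; 4 4-bromo-1,2-bis(TBSO)benzene
Product: 21 (1R,5S,6S,7S)-7-[3,4-bis(TBSO)phenyl]-6-[3,5-bis(TBSO)phenyl]-4-{(E)-2-[3,4-bis(TBSO)phenyl]ethenyl}bicyclo[3.2.1]oct-3-ene-2,8-dione, via arylmagnesium bromide 18 (not isolated), via magnesium enolate 19 (not isolated), via tetrahedral adduct 20 (not isolated)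
Conditions: 4, Mg, THF, 50 °C; then 18 (1.0 equiv) added slowly to 17, CuBr·SMe2 (10 mol%), THF, −78 °C; −78 to 0 °C; aq. NH4Cl
Reagents that add atoms: none
Why: Proposed new method: the arylcopper species formed from Grignard reagent 18 and catalytic CuBr·SMe2 adds 1,4 to the cyclopentenone of 17 and leaves magnesium enolate 19 regiospecifically on the carbon that becomes bridgehead C1, and on warming this enolate attacks the carbonyl of the Weinreb amide that the 2Z arm holds over the same ring face, giving the magnesium-chelated tetrahedral adduct 20, which collapses to the C2 ketone only at the NH4Cl quench. The closest known reaction types are the copper-catalysed tandem conjugate addition–Dieckmann cyclization of enone esters and the acylation of ketone enolates by Weinreb amides, neither of which has been shown to close a bridged, non-enolisable β-diketone. The six-membered ring closes in a 6-(enolendo)-exo-trig mode, the five-membered ring being already in place. C7 is set by attack of the aryl group anti to the neighbouring C6 aryl group, and C1 has no freedom because the arm, fixed trans to the C6 aryl group in step 8, can reach only the enolate face on which it stands, so the new aryl group ends endo, cis to the bridge. The step needs the enone to win over the dienamide as acceptor (a strained, unhindered cyclopentenone against a β,β-disubstituted, donor-conjugated amide) and C-acylation to win over O-acylation, which the Weinreb amide should secure because its O-adduct cannot expel the amide nitrogen and reverts, while the C-adduct is stored as a chelate that sets free no alkoxide able to reopen the diketone. One equivalent of the aryl nucleophile, consumed at −78 °C before warming, should keep the regenerated C8 ketone from further attack.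

**Step 11**
Reactants: 21 hexasilyl ether from step 10
Product: 22 (1R,5S,6S,7S)-7-(3,4-dihydroxyphenyl)-6-(3,5-dihydroxyphenyl)-4-[(E)-2-(3,4-dihydroxyphenyl)ethenyl]bicyclo[3.2.1]oct-3-ene-2,8-dione
Conditions: HF·pyridine, pyridine, THF, 0 °C to rt
Reagents that add atoms: none
Why: Fluoride cleavage of the six aryl silyl ethers under buffered, non-basic conditions should release the phenols without a nucleophilic base that could open the non-enolisable β-diketone by retro-Claisen reaction, and no stereocentre is touched.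

**Compound list**
1 | 5-bromobenzene-1,3-diol | Oc1cc(O)cc(Br)c1 | starting material
2 | 1-bromo-3,5-bis(TBSO)benzene | Brc1cc(O[Si](C)(C)C(C)(C)C)cc(O[Si](C)(C)C(C)(C)C)c1 | intermediate
3 | 4-bromobenzene-1,2-diol | Oc1ccc(Br)cc1O | starting material
4 | 4-bromo-1,2-bis(TBSO)benzene | Brc1ccc(O[Si](C)(C)C(C)(C)C)c(O[Si](C)(C)C(C)(C)C)c1 | intermediate
5 | 3,4-dihydroxybenzaldehyde | O=Cc1ccc(O)c(O)c1 | starting material
6 | 3,4-bis(TBSO)benzaldehyde | O=Cc1ccc(O[Si](C)(C)C(C)(C)C)c(O[Si](C)(C)C(C)(C)C)c1 | intermediate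
7 | (E)-4-(2-iodoethenyl)-1,2-bis(TBSO)benzene | I/C=C/c1ccc(O[Si](C)(C)C(C)(C)C)c(O[Si](C)(C)C(C)(C)C)c1 | intermediate
8 | N-methoxy-N-methylprop-2-ynamide | C#CC(=O)N(C)OC | starting material
9 | (E)-5-[3,4-bis(TBSO)phenyl]-N-methoxy-N-methylpent-4-en-2-ynamide | CON(C)C(=O)C#C/C=C/c1ccc(O[Si](C)(C)C(C)(C)C)c(O[Si](C)(C)C(C)(C)C)c1 | intermediate
10 | (2Z,4E)-5-[3,4-bis(TBSO)phenyl]-3-iodo-N-methoxy-N-methylpenta-2,4-dienamide | CON(C)C(=O)/C=C(\I)/C=C/c1ccc(O[Si](C)(C)C(C)(C)C)c(O[Si](C)(C)C(C)(C)C)c1 | intermediate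
11 | (R)-4-(TBSO)cyclopent-2-en-1-one | O=C1C=C[C@H](O[Si](C)(C)C(C)(C)C)C1 | starting material
12 | [3,5-bis(TBSO)phenyl]magnesium bromide | Br[Mg]c1cc(O[Si](C)(C)C(C)(C)C)cc(O[Si](C)(C)C(C)(C)C)c1 | intermediate (not isolated)
13 | (3S,4R)-3-[3,5-bis(TBSO)phenyl]-4-(TBSO)-1-(trimethylsilyloxy)cyclopent-1-ene | C[Si](C)(C)OC1=C[C@@H](c2cc(O[Si](C)(C)C(C)(C)C)cc(O[Si](C)(C)C(C)(C)C)c2)[C@H](O[Si](C)(C)C(C)(C)C)C1 | intermediate
14 | lithium enolate of the same ring (Li in place of TMS) | [Li]OC1=C[C@@H](c2cc(O[Si](C)(C)C(C)(C)C)cc(O[Si](C)(C)C(C)(C)C)c2)[C@H](O[Si](C)(C)C(C)(C)C)C1 | intermediate (not isolated)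
15 | chlorozinc enolate of the same ring | Cl[Zn]OC1=C[C@@H](c2cc(O[Si](C)(C)C(C)(C)C)cc(O[Si](C)(C)C(C)(C)C)c2)[C@H](O[Si](C)(C)C(C)(C)C)C1 | intermediate (not isolated)
16 | (2Z,4E)-5-[3,4-bis(TBSO)phenyl]-3-{(1S,2S,3R)-2-[3,5-bis(TBSO)phenyl]-3-(TBSO)-5-oxocyclopentyl}-N-methoxy-N-methylpenta-2,4-dienamide | O=C1C[C@@H](O[Si](C)(C)C(C)(C)C)[C@H](c2cc(O[Si](C)(C)C(C)(C)C)cc(O[Si](C)(C)C(C)(C)C)c2)[C@H]1/C(=C\C(=O)N(C)OC)/C=C/c1ccc(O[Si](C)(C)C(C)(C)C)c(O[Si](C)(C)C(C)(C)C)c1 | intermediate
17 | (2Z,4E)-5-[3,4-bis(TBSO)phenyl]-3-{(1S,2S)-2-[3,5-bis(TBSO)phenyl]-5-oxocyclopent-3-en-1-yl}-N-methoxy-N-methylpenta-2,4-dienamide | O=C1C=C[C@H](c2cc(O[Si](C)(C)C(C)(C)C)cc(O[Si](C)(C)C(C)(C)C)c2)[C@H]1/C(=C\C(=O)N(C)OC)/C=C/c1ccc(O[Si](C)(C)C(C)(C)C)c(O[Si](C)(C)C(C)(C)C)c1 | intermediate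
18 | [3,4-bis(TBSO)phenyl]magnesium bromide | Br[Mg]c1ccc(O[Si](C)(C)C(C)(C)C)c(O[Si](C)(C)C(C)(C)C)c1 | intermediate (not isolated)
19 | bromomagnesium enolate after conjugate arylation (new aryl trans to the old one, cis to the arm) | Br[Mg]OC1=C[C@@H](c2ccc(O[Si](C)(C)C(C)(C)C)c(O[Si](C)(C)C(C)(C)C)c2)[C@H](c2cc(O[Si](C)(C)C(C)(C)C)cc(O[Si](C)(C)C(C)(C)C)c2)[C@H]1/C(=C\C(=O)N(C)OC)/C=C/c1ccc(O[Si](C)(C)C(C)(C)C)c(O[Si](C)(C)C(C)(C)C)c1 | intermediate (not isolated)
20 | bicyclic tetrahedral adduct at C2 (bromomagnesium alkoxide, N-methoxy-N-methylamino; ring stereocentres as in 21, C2 undefined) | CON(C)C1(O[Mg]Br)C=C(/C=C/c2ccc(O[Si](C)(C)C(C)(C)C)c(O[Si](C)(C)C(C)(C)C)c2)[C@H]2C(=O)[C@@H]1[C@@H](c1ccc(O[Si](C)(C)C(C)(C)C)c(O[Si](C)(C)C(C)(C)C)c1)[C@@H]2c1cc(O[Si](C)(C)C(C)(C)C)cc(O[Si](C)(C)C(C)(C)C)c1 | intermediate (not isolated)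
21 | (1R,5S,6S,7S)-7-[3,4-bis(TBSO)phenyl]-6-[3,5-bis(TBSO)phenyl]-4-{(E)-2-[3,4-bis(TBSO)phenyl]ethenyl}bicyclo[3.2.1]oct-3-ene-2,8-dione (6-aryl exo, 7-aryl endo) | O=C1C=C(/C=C/c2ccc(O[Si](C)(C)C(C)(C)C)c(O[Si](C)(C)C(C)(C)C)c2)[C@H]2C(=O)[C@@H]1[C@@H](c1ccc(O[Si](C)(C)C(C)(C)C)c(O[Si](C)(C)C(C)(C)C)c1)[C@@H]2c1cc(O[Si](C)(C)C(C)(C)C)cc(O[Si](C)(C)C(C)(C)C)c1 | intermediate
22 | (1R,5S,6S,7S)-7-(3,4-dihydroxyphenyl)-6-(3,5-dihydroxyphenyl)-4-[(E)-2-(3,4-dihydroxyphenyl)ethenyl]bicyclo[3.2.1]oct-3-ene-2,8-dione | O=C1C=C(/C=C/c2ccc(O)c(O)c2)[C@H]2C(=O)[C@@H]1[C@@H](c1ccc(O)c(O)c1)[C@@H]2c1cc(O)cc(O)c1 | target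

**Step count and risks**
Total step count: 11. Longest linear sequence: 8 steps (steps 3, 4, 5, 6, 8, 9, 10, 11, from 3,4-dihydroxybenzaldehyde).

Steps most likely to fail:

Step 10 (bears the label). What may go wrong: quenching of enolate 19 by proton transfer from the acidic arm-bearing α-hydrogen of unreacted 17, or failure of the bridging C-acylation to outrun enolate equilibration. Fallback in known chemistry, setting out from 17 (with 4) and coming back at 21: Grignard reagent 18 is added to 17 with CuBr·SMe2 and TMSCl at −78 °C, which should give the regiodefined trimethylsilyl enol ether F1. DIBAL-H at −78 °C should reduce its Weinreb amide to the (2Z,4E)-dienal F2. BF3·OEt2 in CH2Cl2 at −78 °C should then close the six-membered ring by intramolecular Mukaiyama aldol addition to the bridged β-hydroxy ketone F3 (either carbinol epimer serves). Dess–Martin periodinane with NaHCO3 should oxidise the allylic alcohol and return to 21.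

Step 8. What may go wrong: equilibration of the zinc enolate to the methylene side with loss of silanol, protonation of the enolate by the more acidic product, or loss of the 2Z geometry during coupling. Fallback setting out from 11 and 10 and coming back at 16: 11 is α-iodinated (I2, pyridine, CH2Cl2) to the 2-iodoenone F4, and 10 is converted with Me3SnSnMe3 and Pd(PPh3)4 into the (2Z)-vinylstannane F5. Stille coupling of F4 with F5 (Pd2(dba)3, AsPh3, CuI, DMF) should give the 2-dienyl enone F6. Copper-catalysed conjugate addition of Grignard reagent 12 anti to the silyloxy group, followed by α-protonation and equilibration to the trans isomer, should then give 16.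

Step 9. What may go wrong: base-induced migration of the arm double bond into conjugation with the ketone, or deprotonation at the benzylic γ-carbon of the new enone with erosion of configuration. Fallback setting out from 13 (with 10) and coming back at 17, so that the dienyl ketone never meets DBU: 13 is hydrolysed (aq. citric acid, THF) to the β-silyloxy ketone F7, and DBU eliminates silanol from this simple ketone to give the 4-arylcyclopent-2-enone F8. Kinetic α′-deprotonation (LDA, THF, −78 °C), transmetalation with ZnCl2 and the palladium-catalysed alkenylation with 10 under the conditions of step 8 should deliver 17 directly, with the arm trans to the aryl group.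

**Further compounds**
F1 | step 10 | trimethylsilyl enol ether of the conjugate adduct of 17 (aryls trans, arm cis to the new aryl, Weinreb amide intact) | C[Si](C)(C)OC1=C[C@@H](c2ccc(O[Si](C)(C)C(C)(C)C)c(O[Si](C)(C)C(C)(C)C)c2)[C@H](c2cc(O[Si](C)(C)C(C)(C)C)cc(O[Si](C)(C)C(C)(C)C)c2)[C@H]1/C(=C\C(=O)N(C)OC)/C=C/c1ccc(O[Si](C)(C)C(C)(C)C)c(O[Si](C)(C)C(C)(C)C)c1
F2 | step 10 | corresponding (2Z,4E)-dienal silyl enol ether | C[Si](C)(C)OC1=C[C@@H](c2ccc(O[Si](C)(C)C(C)(C)C)c(O[Si](C)(C)C(C)(C)C)c2)[C@H](c2cc(O[Si](C)(C)C(C)(C)C)cc(O[Si](C)(C)C(C)(C)C)c2)[C@H]1/C(=C\C=O)/C=C/c1ccc(O[Si](C)(C)C(C)(C)C)c(O[Si](C)(C)C(C)(C)C)c1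
F3 | step 10 | 2-hydroxy analogue of 21 (bridged β-hydroxy ketone, ring stereocentres as in 21, carbinol carbon undefined) | OC1C=C(/C=C/c2ccc(O[Si](C)(C)C(C)(C)C)c(O[Si](C)(C)C(C)(C)C)c2)[C@H]2C(=O)[C@@H]1[C@@H](c1ccc(O[Si](C)(C)C(C)(C)C)c(O[Si](C)(C)C(C)(C)C)c1)[C@@H]2c1cc(O[Si](C)(C)C(C)(C)C)cc(O[Si](C)(C)C(C)(C)C)c1
F4 | step 8 | (R)-2-iodo-4-(TBSO)cyclopent-2-en-1-one | O=C1C(I)=C[C@H](O[Si](C)(C)C(C)(C)C)C1
F5 | step 8 | (2Z,4E)-5-[3,4-bis(TBSO)phenyl]-N-methoxy-N-methyl-3-(trimethylstannyl)penta-2,4-dienamide | CON(C)C(=O)/C=C(\[Sn](C)(C)C)/C=C/c1ccc(O[Si](C)(C)C(C)(C)C)c(O[Si](C)(C)C(C)(C)C)c1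
F6 | step 8 | (2Z,4E)-5-[3,4-bis(TBSO)phenyl]-3-[(3R)-3-(TBSO)-5-oxocyclopent-1-en-1-yl]-N-methoxy-N-methylpenta-2,4-dienamide | O=C1C[C@@H](O[Si](C)(C)C(C)(C)C)C=C1/C(=C\C(=O)N(C)OC)/C=C/c1ccc(O[Si](C)(C)C(C)(C)C)c(O[Si](C)(C)C(C)(C)C)c1
F7 | step 9 | (3S,4R)-3-[3,5-bis(TBSO)phenyl]-4-(TBSO)cyclopentan-1-one | O=C1C[C@@H](O[Si](C)(C)C(C)(C)C)[C@H](c2cc(O[Si](C)(C)C(C)(C)C)cc(O[Si](C)(C)C(C)(C)C)c2)C1
F8 | step 9 | (R)-4-[3,5-bis(TBSO)phenyl]cyclopent-2-en-1-one | O=C1C=C[C@H](c2cc(O[Si](C)(C)C(C)(C)C)cc(O[Si](C)(C)C(C)(C)C)c2)C1
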